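**Retrosynthetic overview**
- Target ← acidic removal of three MOM ethers ← trans C3 hydroxylation of a (2S)-flavanone enolate ← CuH-catalysed enantioselective 1,4-reduction of the flat flavone (C2 set by the catalyst, C3 by the substrate).
- Flavone ← one-pot carbonylative alkynylation and cyclisation of an ortho-iodophenol (ring A), an arylacetylene (ring B) and CO, forming C4a–C4, C4–C3 and O1–C2. Ring C is the only ring made; rings A and B are bought as arenes.
- Feature used: ring C is only the three-carbon bridge C2–C3–C4 between O1 (on C8a) and C4a of ring A, and its C4 carbonyl carbon can come from CO. C6 (geranyl) lies between C5–O and C7–O and para to C8a–O, so the iodophenol derives from a mirror-symmetric 4-geranyl-3,5-dioxygenated phenol whose two ortho carbons are equivalent.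
- Iodophenol ← phloroglucinol (bis-MOM ether, TIPS ether, lithiation between the MOM ethers, geranylation, desilylation, iodination); alkyne ← isovanillin (MOM ether, Ohira–Bestmann homologation).

Key step: step 8

Assumption: the sense of induction of the DTBM-SEGPHOS–CuH catalyst on a 2-arylchromone is not certain in advance; (S)-DTBM-SEGPHOS is written, and the (R)-ligand is to be used if hydride is delivered to the other face of C2. "Geranyl" means (2E)-3,7-dimethylocta-2,6-dien-1-yl throughout.

**Step 1**
Reactants: 1 phloroglucinol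
Product: 2 3,5-bis(methoxymethoxy)phenol
Conditions: MOMCl (2.0 equiv), i-Pr2NEt, DMF, 0 °C to rt; chromatographic separation from mono- and tris-ether
Reagents that add atoms: chloromethyl methyl ether, COCCl
Why: Williamson-type O-alkylation of the threefold-symmetric triol with two equivalents of MOMCl should give the bis-ether as the main part of a statistical mixture that separates by polarity, leaving one oxygen free for later differentiation.

**Step 2**
Reactants: 2 3,5-bis(methoxymethoxy)phenol
Product: 3 [3,5-bis(methoxymethoxy)phenoxy]triisopropylsilane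
Conditions: TIPSCl, imidazole, DMF, rt
Reagents that add atoms: chlorotriisopropylsilane, CC(C)[Si](Cl)(C(C)C)C(C)C
Why: Silyl ether formation masks the acidic phenol with a bulky, non-coordinating group, so that the carbon between the two MOM ethers is the only well-chelated site for lithiation.

**Step 3**
Reactants: 3 [3,5-bis(methoxymethoxy)phenoxy]triisopropylsilane, 4 geranyl bromide
Product: 6 [4-geranyl-3,5-bis(methoxymethoxy)phenoxy]triisopropylsilane, via aryllithium 5 (not isolated)
Conditions: n-BuLi, THF, 0 °C; then CuI (10 mol%), 4, −78 °C to rt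
Reagents that add atoms: none
Why: Directed ortho-metalation at the carbon flanked by both MOM ethers (double chelation, the TIPS ether shielding its own ortho carbons) gives aryllithium 5, and its copper-catalysed SN2 allylation at the primary carbon of 4 should keep the E olefin and place the geranyl group at the future C6.

**Step 4**
Reactants: 6 [4-geranyl-3,5-bis(methoxymethoxy)phenoxy]triisopropylsilane
Product: 7 4-geranyl-3,5-bis(methoxymethoxy)phenol
Conditions: Bu4NF, THF, 0 °C
Reagents that add atoms: none
Why: Fluoride-induced desilylation of an aryl silyl ether is fast and leaves MOM ethers and olefins untouched.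

**Step 5**
Reactants: 7 4-geranyl-3,5-bis(methoxymethoxy)phenol
Product: 8 4-geranyl-2-iodo-3,5-bis(methoxymethoxy)phenol
Conditions: I2 (1.0 equiv), NaHCO3, THF/H2O, 0 °C, dark
Reagents that add atoms: iodine, II
Why: Electrophilic aromatic iodination of the phenolate goes ortho to the OH because the para carbon carries the geranyl group, the two ortho carbons are equivalent by symmetry so only one mono-iodide can form, and one equivalent of I2 under bicarbonate is too weak an electrophile to attack the trisubstituted olefins.

**Step 6**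
Reactants: 9 isovanillin
Product: 10 4-methoxy-3-(methoxymethoxy)benzaldehyde
Conditions: MOMCl, i-Pr2NEt, CH2Cl2, 0 °C to rt
Reagents that add atoms: chloromethyl methyl ether, COCCl
Why: MOM ether formation (Williamson-type alkylation) protects the only phenol and is compatible with the aldehyde.

**Step 7**
Reactants: 10 4-methoxy-3-(methoxymethoxy)benzaldehyde
Product: 11 4-ethynyl-1-methoxy-2-(methoxymethoxy)benzene
Conditions: dimethyl (1-diazo-2-oxopropyl)phosphonate, K2CO3, MeOH, rt
Reagents that add atoms: dimethyl (1-diazo-2-oxopropyl)phosphonate, CC(=O)C(=[N+]=[N-])P(=O)(OC)OC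
Why: Ohira–Bestmann homologation: methanolysis of the reagent gives the diazomethylphosphonate anion, which adds to the aldehyde, loses phosphate and N2 and rearranges by 1,2-hydrogen shift to the terminal alkyne under base mild enough for the MOM ether.

**Step 8**
Reactants: 8 4-geranyl-2-iodo-3,5-bis(methoxymethoxy)phenol, 11 4-ethynyl-1-methoxy-2-(methoxymethoxy)benzene, 12 carbon monoxide
Product: 15 6-geranyl-5,7-bis(methoxymethoxy)-2-[4-methoxy-3-(methoxymethoxy)phenyl]-4H-chromen-4-one, via ynone 13 (not isolated), via enaminone 14 (not isolated)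
Conditions: PdCl2(PPh3)2 (5 mol%), CO (20 bar), Et2NH, 120 °C, autoclave
Reagents that add atoms: none
Why: Zerovalent palladium formed from PdCl2(PPh3)2 inserts into the C–I bond at the future C4a of 8, CO inserts to give the aroylpalladium species, and amine-assisted alkynyl transfer from 11 with reductive elimination gives ynone 13 (bonds C4a–C4 and C4–C3), a copper-free carbonylative Sonogashira coupling. Et2NH then adds to the β-carbon of 13 to give enaminone 14, and the phenol oxygen closes ring C by 6-endo attack at C2 with loss of Et2NH (addition–elimination, bond O1–C2). The closest known reaction type is the palladium-catalysed carbonylative coupling and cyclisation of 2-iodophenols with terminal arylacetylenes in secondary amines to flavones. No stereocentre is formed, since 15 is flat. The step needs carbonylation to outrun direct alkynylation (which would lead to a 2-arylbenzofuran) and 6-endo closure to outrun 5-exo closure (aurone); CO pressure without a copper co-catalyst should secure the first, and the enaminone, whose only electrophilic carbon is C2, the second. The geranyl group is fixed at C6 because the iodine of 8 sits at one of the two symmetry-equivalent ortho carbons of 7.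

**Step 9**
Reactants: 15 6-geranyl-5,7-bis(methoxymethoxy)-2-[4-methoxy-3-(methoxymethoxy)phenyl]-4H-chromen-4-one
Product: 17 (2S)-6-geranyl-5,7-bis(methoxymethoxy)-2-[4-methoxy-3-(methoxymethoxy)phenyl]chroman-4-one, via silyl enol ether 16 (not isolated)
Conditions: Cu(OAc)2 (5 mol%), (S)-DTBM-SEGPHOS (5.5 mol%), (EtO)2MeSiH (2 equiv), toluene, 0 °C to rt; then AcOH, H2O/THF, 0 °C
Reagents that add atoms: none
Why: Asymmetric 1,4-hydrosilylation by a ligated monovalent copper hydride, a reaction type known for 2-substituted chromones and β-aryl cyclic enones, should deliver hydride to one face of C2 and so set the C2 stereocentre under catalyst control, while silylation of the copper enolate to 16 shields the ketone from 1,2-reduction, the unactivated geranyl olefins stay inert, and mild hydrolysis frees the (2S)-flavanone without an enolate that could open ring C.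

**Step 10**
Reactants: 17 (2S)-6-geranyl-5,7-bis(methoxymethoxy)-2-[4-methoxy-3-(methoxymethoxy)phenyl]chroman-4-one
Product: 19 (2R,3R)-6-geranyl-3-hydroxy-5,7-bis(methoxymethoxy)-2-[4-methoxy-3-(methoxymethoxy)phenyl]chroman-4-one, via sodium enolate 18 (not isolated)
Conditions: NaN(SiMe3)2, THF, −78 °C; then 2-(phenylsulfonyl)-3-phenyloxaziridine, −78 °C; AcOH quench at −78 °C
Reagents that add atoms: 2-(phenylsulfonyl)-3-phenyloxaziridine, O=S(=O)(c1ccccc1)N1OC1c1ccccc1
Why: Electrophilic hydroxylation of a ketone enolate by an N-sulfonyloxaziridine should occur at C3 of 18 on the face anti to the C2 aryl group, so that C3 is set trans to C2 by substrate control (2S becomes 2R only through the change in CIP priority), and the oxaziridine does not epoxidise the geranyl olefins at this temperature.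

**Step 11**
Reactants: 19 (2R,3R)-6-geranyl-3-hydroxy-5,7-bis(methoxymethoxy)-2-[4-methoxy-3-(methoxymethoxy)phenyl]chroman-4-one
Product: 20 4'-O-methyldiplacol
Conditions: 3 M aq. HCl, MeOH, rt to 40 °C
Reagents that add atoms: none
Why: Acid-catalysed acetal exchange transfers the three MOM groups to methanol, the trans-dihydroflavonol is configurationally stable to acid, and the mild temperature should keep the C6 geranyl group from cyclising onto the flanking C5 or C7 hydroxyl.

**Compound list**
1 | phloroglucinol (benzene-1,3,5-triol) | Oc1cc(O)cc(O)c1 | starting material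
2 | 3,5-bis(methoxymethoxy)phenol | COCOc1cc(O)cc(OCOC)c1 | intermediate
3 | [3,5-bis(methoxymethoxy)phenoxy]triisopropylsilane | COCOc1cc(OCOC)cc(O[Si](C(C)C)(C(C)C)C(C)C)c1 | intermediate
4 | geranyl bromide, (2E)-1-bromo-3,7-dimethylocta-2,6-diene | BrC/C=C(\C)CCC=C(C)C | starting material
5 | [2,6-bis(methoxymethoxy)-4-(triisopropylsilyloxy)phenyl]lithium | [Li]c1c(OCOC)cc(O[Si](C(C)C)(C(C)C)C(C)C)cc1OCOC | intermediate
6 | [4-geranyl-3,5-bis(methoxymethoxy)phenoxy]triisopropylsilane | COCOc1cc(O[Si](C(C)C)(C(C)C)C(C)C)cc(OCOC)c1C/C=C(\C)CCC=C(C)C | intermediate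
7 | 4-geranyl-3,5-bis(methoxymethoxy)phenol | Oc1cc(OCOC)c(C/C=C(\C)CCC=C(C)C)c(OCOC)c1 | intermediate
8 | 4-geranyl-2-iodo-3,5-bis(methoxymethoxy)phenol | Oc1cc(OCOC)c(C/C=C(\C)CCC=C(C)C)c(OCOC)c1I | intermediate
9 | isovanillin (3-hydroxy-4-methoxybenzaldehyde) | COc1ccc(C=O)cc1O | starting material
10 | 4-methoxy-3-(methoxymethoxy)benzaldehyde | COCOc1cc(C=O)ccc1OC | intermediate
11 | 4-ethynyl-1-methoxy-2-(methoxymethoxy)benzene | C#Cc1ccc(OC)c(OCOC)c1 | intermediate
12 | carbon monoxide | [C-]#[O+] | starting material
13 | 1-[3-geranyl-6-hydroxy-2,4-bis(methoxymethoxy)phenyl]-3-[4-methoxy-3-(methoxymethoxy)phenyl]prop-2-yn-1-one | COCOc1cc(C#CC(=O)c2c(O)cc(OCOC)c(C/C=C(\C)CCC=C(C)C)c2OCOC)ccc1OC | intermediate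
14 | 3-(diethylamino)-1-[3-geranyl-6-hydroxy-2,4-bis(methoxymethoxy)phenyl]-3-[4-methoxy-3-(methoxymethoxy)phenyl]prop-2-en-1-one (enamine olefin geometry not defined) | CCN(CC)C(=CC(=O)c1c(O)cc(OCOC)c(C/C=C(\C)CCC=C(C)C)c1OCOC)c1ccc(OC)c(OCOC)c1 | intermediate
15 | 6-geranyl-5,7-bis(methoxymethoxy)-2-[4-methoxy-3-(methoxymethoxy)phenyl]-4H-chromen-4-one | COc1ccc(-c2cc(=O)c3c(OCOC)c(C/C=C(\C)CCC=C(C)C)c(OCOC)cc3o2)cc1OCOC | intermediate
16 | (2S)-4-[diethoxy(methyl)silyloxy]-6-geranyl-5,7-bis(methoxymethoxy)-2-[4-methoxy-3-(methoxymethoxy)phenyl]-2H-chromene | COc1ccc([C@H]2Oc3cc(OCOC)c(C/C=C(\C)CCC=C(C)C)c(OCOC)c3C(O[Si](C)(OCC)OCC)=C2)cc1OCOC | intermediate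
17 | (2S)-6-geranyl-5,7-bis(methoxymethoxy)-2-[4-methoxy-3-(methoxymethoxy)phenyl]chroman-4-one | COc1ccc([C@H]2Oc3cc(OCOC)c(C/C=C(\C)CCC=C(C)C)c(OCOC)c3C(=O)C2)cc1OCOC | intermediate
18 | sodium (2S)-6-geranyl-5,7-bis(methoxymethoxy)-2-[4-methoxy-3-(methoxymethoxy)phenyl]-2H-chromen-4-olate | COc1ccc([C@H]2Oc3cc(OCOC)c(C/C=C(\C)CCC=C(C)C)c(OCOC)c3C([O-])=C2)cc1OCOC.[Na+] | intermediate
19 | (2R,3R)-6-geranyl-3-hydroxy-5,7-bis(methoxymethoxy)-2-[4-methoxy-3-(methoxymethoxy)phenyl]chroman-4-one (2,3-trans) | COc1ccc([C@H]2Oc3cc(OCOC)c(C/C=C(\C)CCC=C(C)C)c(OCOC)c3C(=O)[C@@H]2O)cc1OCOC | intermediate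
20 | 4'-O-methyldiplacol, (2R,3R)-6-geranyl-3,5,7-trihydroxy-2-(3-hydroxy-4-methoxyphenyl)chroman-4-one | COc1ccc([C@H]2Oc3cc(O)c(C/C=C(\C)CCC=C(C)C)c(O)c3C(=O)[C@@H]2O)cc1O | target

**Step count**
Total: 11 steps. Longest linear sequence: 9 steps (steps 1–5, then 8–11, from phloroglucinol).

**Steps most likely to fail**

Step 9. Hydride transfer to the hindered, donor-substituted C2 may stall, the two faces of C2 may be poorly distinguished, or the ketone may be reduced further to the flavan-4-ol. The fallback sets out from 15. Conjugate reduction with LiBH(s-Bu)3 in THF at −78 °C should give the racemic flavanone F1. Kinetic resolution of F1 by asymmetric transfer hydrogenation with Cp*RhCl(TsDPEN) in HCO2H/Et3N, using the enantiomer of the diamine ligand that reduces the 2R ketone faster, should convert the 2R half into the cis-(2R,4R)-flavan-4-ol F2, which is separated. The unreacted (2S)-flavanone is 17, where the route is rejoined.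

Step 8. Direct alkynylation followed by cyclisation to a 2-arylbenzofuran, aminocarbonylation of the aroylpalladium species by Et2NH, or slow oxidative addition to the electron-rich phenolate may compete with the carbonylative coupling. The fallback sets out from 8 and 11 and builds the ynone without palladium or CO. Silylation of 8 with TBSCl and imidazole should give the silyl ether F3. Lithiation of 11 with n-BuLi at −78 °C and acylation with N-methoxy-N-methylcarbamoyl chloride should give the N-methoxy-N-methylpropiolamide F4. Iodine–magnesium exchange of F3 with i-PrMgCl·LiCl at −20 °C and addition to F4 should give the silyl ynone F5. Desilylation with Bu4NF buffered by AcOH should give ynone 13, and treating 13 with Et2NH in EtOH should close ring C through enaminone 14 to 15, where the route is rejoined.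

Step 10. The enolate may open ring C by retro-oxa-Michael reaction, with loss of the C2 configuration, or may add to the sulfonimine by-product. The fallback sets out from silyl enol ether 16, taken on without hydrolysis, and avoids any base. Rubottom oxidation with dimethyldioxirane (1.0 equiv) in acetone/CH2Cl2 at −78 °C should oxidise the electron-rich enol ether faster than the geranyl olefins, on the face anti to the C2 aryl group, and give after silyl migration the 3-silyloxy ketone F6. Hydrolysis of F6 with AcOH in aqueous THF should give 19, where the route is rejoined.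

**Further compounds**
F1 | step 9 | racemic 6-geranyl-5,7-bis(methoxymethoxy)-2-[4-methoxy-3-(methoxymethoxy)phenyl]chroman-4-one | COc1ccc(C2Oc3cc(OCOC)c(C/C=C(\C)CCC=C(C)C)c(OCOC)c3C(=O)C2)cc1OCOC
F2 | step 9 | (2R,4R)-6-geranyl-5,7-bis(methoxymethoxy)-2-[4-methoxy-3-(methoxymethoxy)phenyl]chroman-4-ol (2,4-cis) | COc1ccc([C@@H]2Oc3cc(OCOC)c(C/C=C(\C)CCC=C(C)C)c(OCOC)c3[C@H](O)C2)cc1OCOC
F3 | step 8 | tert-butyl[4-geranyl-2-iodo-3,5-bis(methoxymethoxy)phenoxy]dimethylsilane | CC(C)(C)[Si](C)(C)Oc1cc(OCOC)c(C/C=C(\C)CCC=C(C)C)c(OCOC)c1I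
F4 | step 8 | N-methoxy-3-[4-methoxy-3-(methoxymethoxy)phenyl]-N-methylprop-2-ynamide | COc1ccc(C#CC(=O)N(C)OC)cc1OCOC
F5 | step 8 | 1-[6-(tert-butyldimethylsilyloxy)-3-geranyl-2,4-bis(methoxymethoxy)phenyl]-3-[4-methoxy-3-(methoxymethoxy)phenyl]prop-2-yn-1-one | COc1ccc(C#CC(=O)c2c(O[Si](C)(C)C(C)(C)C)cc(OCOC)c(C/C=C(\C)CCC=C(C)C)c2OCOC)cc1OCOC
F6 | step 10 | (2R,3R)-3-[diethoxy(methyl)silyloxy]-6-geranyl-5,7-bis(methoxymethoxy)-2-[4-methoxy-3-(methoxymethoxy)phenyl]chroman-4-one | COc1ccc([C@H]2Oc3cc(OCOC)c(C/C=C(\C)CCC=C(C)C)c(OCOC)c3C(=O)[C@@H]2O[Si](C)(OCC)OCC)cc1OCOC
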